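The cyclohexane ring is opened between the alkylidene-bearing ring carbon (C5) and the neighbouring CHCl carbon (C6) that sits next to the CMe2 centre (C1). The array Cl–C6–C5(=C7)–C8–Br, two ring carbons plus the exocyclic two-carbon arm, is a (Z)-1,4-difunctionalised but-2-ene and therefore the retron of a 1-vinylcyclohexene. Ring-closing enyne metathesis of an acyclic 1,7-enyne (terminal alkyne at C5, vinyl group on C1) forges C5–C6 as the ring alkene and shifts the alkene CH2 to C8 in one operation. Singlet-oxygen [4+2] addition then locks the Z geometry and oxygenates C6 and C8; invertive halogenation finishes.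

Key step: step 7

Atom labels used in the text: C1 = CMe2, C2 = CHBr, C3 = CH2, C4 = CHCl, C5 = alkylidene ring carbon, C6 = CHCl next to C1, C7 = exocyclic =CH, C8 = CH2Br.

Assumption: the diisopinocampheylborane reagents follow their usual sense, the (+)-α-pinene series adding to the Si face of an aldehyde and the (−)-α-pinene series to the Re face; if the sense were opposite, the pinene antipodes of steps 1 and 4 are exchanged.

Step 1
Reactants: 1 3-(trimethylsilyl)prop-2-ynal; 2 B-allyldiisopinocampheylborane of the (−)-α-pinene series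
Product: 4 (R)-1-(trimethylsilyl)hex-5-en-1-yn-3-ol, via boryl ether 3 (not isolated)
Conditions: Et2O, −78 °C; then HOCH2CH2NH2, rt
Reagents that add atoms: none
Why: Brown allylboration through a closed chair transition state, in which the (−)-α-pinene-derived reagent should deliver allyl to the Re face of the ynal and set C4 as the (R)-carbinol that is later inverted to the (S)-chloride.

Step 2
Reactants: 4 (R)-1-(trimethylsilyl)hex-5-en-1-yn-3-ol
Product: 5 (R)-tert-butyldimethyl((1-(trimethylsilyl)hex-5-en-1-yn-3-yl)oxy)silane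
Conditions: TBSCl, imidazole, DMF, rt
Reagents that add atoms: tert-butyldimethylsilyl chloride, CC(C)(C)[Si](C)(C)Cl
Why: Silyl ether formation at the secondary propargylic alcohol masks the C4 oxygen through ozonolysis, prenylation and bromination without touching the stereocentre.

Step 3
Reactants: 5 (R)-tert-butyldimethyl((1-(trimethylsilyl)hex-5-en-1-yn-3-yl)oxy)silane
Product: 7 (R)-3-((tert-butyldimethylsilyl)oxy)-5-(trimethylsilyl)pent-4-ynal, via ozonide 6 (not isolated)
Conditions: O3, CH2Cl2, −78 °C; then PPh3, −78 °C to rt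
Reagents that add atoms: ozone, [O-][O+]=O
Why: Ozonolysis with reductive work-up cleaves the terminal alkene much faster than the silylated alkyne and gives the β-silyloxy aldehyde (C2), which is used without delay to avoid β-elimination.

Step 4
Reactants: 7 (R)-3-((tert-butyldimethylsilyl)oxy)-5-(trimethylsilyl)pent-4-ynal; 8 3-methylbuta-1,2-diene
Product: 11 (3R,5R)-3-((tert-butyldimethylsilyl)oxy)-6,6-dimethyl-1-(trimethylsilyl)oct-7-en-1-yn-5-ol, via prenylborane 9 (not isolated), via boryl ether 10 (not isolated)
Conditions: (−)-Ipc2BH [(+)-α-pinene series], THF, −25 °C (with 8); then 7, Et2O, −78 °C; then HOCH2CH2NH2, rt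
Reagents that add atoms: none
Why: Hydroboration of the allene gives the prenylborane, which adds through its γ-carbon (Brown reverse prenylation, chair transition state) to the Si face of the aldehyde under reagent control, creating the quaternary C1 with its vinyl group (C6=CH2) and the (R)-carbinol at C2.

Step 5
Reactants: 11 (3R,5R)-3-((tert-butyldimethylsilyl)oxy)-6,6-dimethyl-1-(trimethylsilyl)oct-7-en-1-yn-5-ol
Product: 12 tert-butyl(((3R,5S)-5-bromo-6,6-dimethyl-1-(trimethylsilyl)oct-7-en-1-yn-3-yl)oxy)dimethylsilane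
Conditions: CBr4, P(n-C8H17)3, 1-methylcyclohexene, toluene, 70 °C
Reagents that add atoms: tetrabromomethane, BrC(Br)(Br)Br
Why: Appel bromination with a small, strongly nucleophilic trialkylphosphine, the variant used for neopentylic secondary alcohols, should displace the alkoxyphosphonium by SN2 with inversion to the (S)-bromide at C2 while 1-methylcyclohexene scavenges HBr.

Step 6
Reactants: 12 tert-butyl(((3R,5S)-5-bromo-6,6-dimethyl-1-(trimethylsilyl)oct-7-en-1-yn-3-yl)oxy)dimethylsilane
Product: 13 (3R,5S)-5-bromo-6,6-dimethyloct-7-en-1-yn-3-ol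
Conditions: Bu4NF, AcOH, THF, 0 °C to rt
Reagents that add atoms: none
Why: Fluoride-mediated desilylation removes the O-silyl and the alkynyl C-silyl group in one operation, and the acetic acid buffer suppresses E2 loss of HBr from the secondary bromide.

Step 7
Reactants: 13 (3R,5S)-5-bromo-6,6-dimethyloct-7-en-1-yn-3-ol
Product: 14 (1R,5S)-5-bromo-4,4-dimethyl-2-vinylcyclohex-2-en-1-ol
Conditions: second-generation Grubbs catalyst (H2IMes)(PCy3)Cl2Ru=CHPh (5–10 mol %), ethylene (1 atm), toluene, 60–80 °C
Reagents that add atoms: none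
Why: Ring-closing enyne metathesis: the ruthenium alkylidene adds to the terminal alkyne by [2+2] cycloaddition, the ruthenacyclobutene opens to a vinylcarbene, and this carbene is captured by the vinyl group on C1 through a second [2+2] addition and cycloreversion, so that C6 becomes bonded to C5 and the former alkene CH2 ends up on the alkyne terminus as C8. The closest known reaction type is the ethylene-assisted ring-closing metathesis of terminal 1,7-enynes to 1-vinylcyclohexenes. The six-membered ring closes in the exo mode, C6 joining the internal alkyne carbon C5; endo closure to a seven-membered 1,3-diene is the alternative. No stereocentre is created, C2 and C4 are untouched, and the C5–C6 bond made here as the ring C=C keeps its sigma component in the target after the pi bond is moved to C5=C7 in step 8. The step needs exo over endo closure and tolerance of the free propargylic hydroxyl and the secondary bromide; the kinetic preference for six-membered rings, the gem-dimethyl group at C1 (which also rules out alkene migration) and the ethylene atmosphere, which keeps the catalyst as its methylidene and suppresses alkyne oligomerisation, should secure this.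

Step 8
Reactants: 14 (1R,5S)-5-bromo-4,4-dimethyl-2-vinylcyclohex-2-en-1-ol
Product: 16 (1R,3R,5S,Z)-5-bromo-2-(2-hydroxyethylidene)-4,4-dimethylcyclohexane-1,3-diol, via endoperoxide 15 (not isolated)
Conditions: O2, tetraphenylporphyrin (cat.), visible light, CH2Cl2, −20 °C; then thiourea, MeOH, rt
Reagents that add atoms: dioxygen, O=O
Why: [4+2] cycloaddition of singlet oxygen to the s-cis diene gives the 3,6-dihydro-1,2-dioxine, whose ring forces C8 cis to C6 (Z) and whose C6–O bond should form cis to the C4 hydroxyl, because in the half-chair with pseudoaxial C4–OH and axial C2–Br that hydroxyl hydrogen-bonds the incoming oxygen while the pseudoaxial C1 methyl shields the opposite face; thiourea then reduces the O–O bond to the triol.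

Step 9
Reactants: 16 (1R,3R,5S,Z)-5-bromo-2-(2-hydroxyethylidene)-4,4-dimethylcyclohexane-1,3-diol
Product: 17 (1R,3R,5S,Z)-5-bromo-2-(2-((tert-butyldimethylsilyl)oxy)ethylidene)-4,4-dimethylcyclohexane-1,3-diol
Conditions: TBSCl (1.05 equiv), imidazole, CH2Cl2, −20 to 0 °C
Reagents that add atoms: tert-butyldimethylsilyl chloride, CC(C)(C)[Si](C)(C)Cl
Why: Selective silyl ether formation, since the primary allylic hydroxyl reacts far faster than the two secondary ones, one of which is neopentylic.

Step 10
Reactants: 17 (1R,3R,5S,Z)-5-bromo-2-(2-((tert-butyldimethylsilyl)oxy)ethylidene)-4,4-dimethylcyclohexane-1,3-diol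
Product: 18 tert-butyl((Z)-2-((2S,4S,6S)-4-bromo-2,6-dichloro-3,3-dimethylcyclohexylidene)ethoxy)dimethylsilane
Conditions: PPh3, hexachloroacetone, CH2Cl2, 0 °C to rt
Reagents that add atoms: hexachloroacetone, O=C(C(Cl)(Cl)Cl)C(Cl)(Cl)Cl
Why: Appel-type deoxychlorination of allylic alcohols, in which chloride attacks each alkoxyphosphonium by SN2 with inversion and little allylic transposition, should turn both carbinols (C4 and C6, cis to C2–Br) into the cis-dichloride trans to bromine and leave the Z alkene untouched.

Step 11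
Reactants: 18 tert-butyl((Z)-2-((2S,4S,6S)-4-bromo-2,6-dichloro-3,3-dimethylcyclohexylidene)ethoxy)dimethylsilane
Product: 19 (2S,4S,6S,Z)-4-bromo-1-(2-bromoethylidene)-2,6-dichloro-3,3-dimethylcyclohexane
Conditions: Ph3PBr2, CH2Cl2, 0 °C to rt
Reagents that add atoms: dibromotriphenylphosphorane, BrP(Br)(c1ccccc1)(c1ccccc1)c1ccccc1
Why: Direct conversion of a silyl ether into a bromide with Ph3PBr2 (silyloxyphosphonium, then SN2 by bromide at the primary allylic carbon) is neutral and mild, so the secondary chlorides, the secondary bromide and the alkene geometry should be retained.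

Compound list
1 | 3-(trimethylsilyl)prop-2-ynal | O=CC#C[Si](C)(C)C | starting material
2 | B-allyldiisopinocampheylborane, enantiomer derived from (−)-α-pinene (commercial pentane solution) | C=CCB([C@H]1C[C@H]2C[C@@H]([C@@H]1C)C2(C)C)[C@H]1C[C@H]2C[C@@H]([C@@H]1C)C2(C)C | starting material
3 | (R)-1-(trimethylsilyl)hex-5-en-1-yn-3-yl diisopinocampheylborinate | C=CC[C@@H](OB([C@H]1C[C@H]2C[C@@H]([C@@H]1C)C2(C)C)[C@H]1C[C@H]2C[C@@H]([C@@H]1C)C2(C)C)C#C[Si](C)(C)C | intermediate
4 | (R)-1-(trimethylsilyl)hex-5-en-1-yn-3-ol | C=CC[C@@H](O)C#C[Si](C)(C)C | intermediate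
5 | (R)-tert-butyldimethyl((1-(trimethylsilyl)hex-5-en-1-yn-3-yl)oxy)silane | C=CC[C@@H](O[Si](C)(C)C(C)(C)C)C#C[Si](C)(C)C | intermediate
6 | secondary ozonide (1,2,4-trioxolane) of 5, mixture at the trioxolane carbon | O1COOC1C[C@@H](O[Si](C)(C)C(C)(C)C)C#C[Si](C)(C)C | intermediate
7 | (R)-3-((tert-butyldimethylsilyl)oxy)-5-(trimethylsilyl)pent-4-ynal | O=CC[C@@H](O[Si](C)(C)C(C)(C)C)C#C[Si](C)(C)C | intermediate
8 | 3-methylbuta-1,2-diene | CC(C)=C=C | starting material
9 | B-(3-methylbut-2-enyl)diisopinocampheylborane, (+)-α-pinene series | CC(C)=CCB([C@@H]1C[C@@H]2C[C@H]([C@H]1C)C2(C)C)[C@@H]1C[C@@H]2C[C@H]([C@H]1C)C2(C)C | intermediate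
10 | diisopinocampheylborinate of 11 | C=CC(C)(C)[C@H](OB([C@@H]1C[C@@H]2C[C@H]([C@H]1C)C2(C)C)[C@@H]1C[C@@H]2C[C@H]([C@H]1C)C2(C)C)C[C@@H](O[Si](C)(C)C(C)(C)C)C#C[Si](C)(C)C | intermediate
11 | (3R,5R)-3-((tert-butyldimethylsilyl)oxy)-6,6-dimethyl-1-(trimethylsilyl)oct-7-en-1-yn-5-ol | C=CC(C)(C)[C@H](O)C[C@@H](O[Si](C)(C)C(C)(C)C)C#C[Si](C)(C)C | intermediate
12 | tert-butyl(((3R,5S)-5-bromo-6,6-dimethyl-1-(trimethylsilyl)oct-7-en-1-yn-3-yl)oxy)dimethylsilane | C=CC(C)(C)[C@@H](Br)C[C@@H](O[Si](C)(C)C(C)(C)C)C#C[Si](C)(C)C | intermediate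
13 | (3R,5S)-5-bromo-6,6-dimethyloct-7-en-1-yn-3-ol | C=CC(C)(C)[C@@H](Br)C[C@@H](O)C#C | intermediate
14 | (1R,5S)-5-bromo-4,4-dimethyl-2-vinylcyclohex-2-en-1-ol | CC1(C)[C@@H](Br)C[C@@H](O)C(C=C)=C1 | intermediate
15 | (5R,7S,8aR)-7-bromo-8,8-dimethyl-3,5,6,7,8,8a-hexahydrobenzo[c][1,2]dioxin-5-ol | CC1(C)[C@@H](Br)C[C@@H](O)C2=CCOO[C@@H]12 | intermediate
16 | (1R,3R,5S,Z)-5-bromo-2-(2-hydroxyethylidene)-4,4-dimethylcyclohexane-1,3-diol | CC1(C)[C@@H](Br)C[C@@H](O)/C(=C/CO)[C@H]1O | intermediate
17 | (1R,3R,5S,Z)-5-bromo-2-(2-((tert-butyldimethylsilyl)oxy)ethylidene)-4,4-dimethylcyclohexane-1,3-diol | CC1(C)[C@@H](Br)C[C@@H](O)/C(=C/CO[Si](C)(C)C(C)(C)C)[C@H]1O | intermediate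
18 | tert-butyl((Z)-2-((2S,4S,6S)-4-bromo-2,6-dichloro-3,3-dimethylcyclohexylidene)ethoxy)dimethylsilane | CC1(C)[C@@H](Br)C[C@H](Cl)/C(=C/CO[Si](C)(C)C(C)(C)C)[C@@H]1Cl | intermediate
19 | (2S,4S,6S,Z)-4-bromo-1-(2-bromoethylidene)-2,6-dichloro-3,3-dimethylcyclohexane | CC1(C)[C@@H](Br)C[C@H](Cl)/C(=C/CBr)[C@@H]1Cl | target

Total step count: 11. Longest linear sequence: 11 steps (1 to 19).

Steps most likely to fail

Step 5. Backside displacement at the neopentylic C2 carbinol is slow, so ionisation of the alkoxyphosphonium may compete and lead to elimination, to 1,2-shift of methyl or vinyl, or to loss of stereochemical integrity. The fallback moves the bromination onto the ring. It sets out from 11: the alkynyl silyl group alone is removed with K2CO3 in MeOH to give (3R,5R)-3-((tert-butyldimethylsilyl)oxy)-6,6-dimethyloct-7-en-1-yn-5-ol F1. Ring-closing enyne metathesis under the conditions of step 7 then gives (1R,5R)-5-((tert-butyldimethylsilyl)oxy)-2,2-dimethyl-4-vinylcyclohex-3-en-1-ol F2, in which the C2 hydroxyl is equatorial on a half-chair and its backside is open along the axial direction anti to the pseudoaxial C1 methyl. Appel bromination in this cyclic setting (CBr4, P(n-C8H17)3, 1-methylcyclohexene, toluene, 70 °C), the setting in which neopentylic cyclohexanols are displaced with inversion, should give (((1R,5S)-5-bromo-4,4-dimethyl-2-vinylcyclohex-2-en-1-yl)oxy)(tert-butyl)dimethylsilane F3. Bu4NF/AcOH then returns to the route at 14.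

Step 8. The singlet-oxygen addition may show poor facial selectivity at C6, with attack on the less hindered face of the all-equatorial half-chair, anti to the C4 hydroxyl, or may be diverted into ene-type oxidation. The fallback replaces kinetic control by equilibration. It sets out from 15, taken as a mixture at C6. Et3N in CH2Cl2 (Kornblum–DeLaMare rearrangement, removal of the unhindered C8 hydrogen) gives the lactol (4R,6S)-6-bromo-7,7-dimethyl-2,4,5,6,7,7a-hexahydro-1-benzofuran-2,4-diol F4. Lactol-selective oxidation with Ag2CO3 on Celite (Fétizon oxidation) gives the butenolide (4R,6S,7aR)-6-bromo-4-hydroxy-7,7-dimethyl-5,6,7,7a-tetrahydro-1-benzofuran-2(4H)-one F5. Its C6 centre is the γ-carbon of the butenolide and should equilibrate under DBU, through the 2-oxidofuran, to the epimer with C6–O cis to C2–Br, the only one that lets the planar butenolide coexist with equatorial C2–Br and C4–OH. Reduction with i-Bu2AlH (CH2Cl2, −78 to 0 °C) gives the (Z)-triol and returns to the route at 16.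

Step 10. Substitution at the neopentylic allylic C6 carbinol may be incomplete or misdirected: allylic transposition (SN2′), elimination to a diene, or arrest as a cyclic phosphorane bridging the cis-1,3-diol; the second chloride must also enter syn to the first. The fallback introduces the two chlorides one at a time, the hindered one first. It sets out from 17: TESCl and imidazole at −20 °C should silylate the less hindered C4 hydroxyl to give the C4 triethylsilyl ether of 17 with free C6–OH F6. PPh3/hexachloroacetone then acts on the single C6 carbinol, whose backside is free of a syn-axial chlorine, to give the C6 chloride (inverted) bearing C4–OSiEt3 F7. PPTS in MeOH removes the triethylsilyl group selectively to give the C4 alcohol with C6 chloride F8. A second PPh3/hexachloroacetone chlorination at C4 returns to the route at 18.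

Further compounds
F1 | step 5 | (3R,5R)-3-((tert-butyldimethylsilyl)oxy)-6,6-dimethyloct-7-en-1-yn-5-ol | C=CC(C)(C)[C@H](O)C[C@@H](O[Si](C)(C)C(C)(C)C)C#C
F2 | step 5 | (1R,5R)-5-((tert-butyldimethylsilyl)oxy)-2,2-dimethyl-4-vinylcyclohex-3-en-1-ol | CC1(C)[C@H](O)C[C@@H](O[Si](C)(C)C(C)(C)C)C(C=C)=C1
F3 | step 5 | (((1R,5S)-5-bromo-4,4-dimethyl-2-vinylcyclohex-2-en-1-yl)oxy)(tert-butyl)dimethylsilane | CC1(C)[C@@H](Br)C[C@@H](O[Si](C)(C)C(C)(C)C)C(C=C)=C1
F4 | step 8 | (4R,6S)-6-bromo-7,7-dimethyl-2,4,5,6,7,7a-hexahydro-1-benzofuran-2,4-diol (mixture at C2 and C7a) | CC1(C)[C@@H](Br)C[C@@H](O)C2=CC(O)OC12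
F5 | step 8 | (4R,6S,7aR)-6-bromo-4-hydroxy-7,7-dimethyl-5,6,7,7a-tetrahydro-1-benzofuran-2(4H)-one | CC1(C)[C@@H](Br)C[C@@H](O)C2=CC(=O)O[C@@H]12
F6 | step 10 | C4 triethylsilyl ether of 17 with free C6–OH | CC1(C)[C@@H](Br)C[C@@H](O[Si](CC)(CC)CC)/C(=C/CO[Si](C)(C)C(C)(C)C)[C@H]1O
F7 | step 10 | C6 chloride (inverted) bearing C4–OSiEt3 | CC1(C)[C@@H](Br)C[C@@H](O[Si](CC)(CC)CC)/C(=C/CO[Si](C)(C)C(C)(C)C)[C@@H]1Cl
F8 | step 10 | C4 alcohol with C6 chloride | CC1(C)[C@@H](Br)C[C@@H](O)/C(=C/CO[Si](C)(C)C(C)(C)C)[C@@H]1Cl
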